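# Synthesis plan for methyl 2-[3-(3-chloro-6-hydroxy-2,4-dimethoxyphenyl)-2-oxopropyl]-3-hydroxy-5-methylbenzoate (18)

Atom labels used throughout: ring A carries CO2Me at C1, CH3 at C3, OH at C5 and the chain at C6. Ring B carries the chain at C1′, OH at C2′, OMe at C4′ and C6′, and Cl at C5′. The chain is CaH2–Cb(=O)–CcH2, with Ca on C6 and Cc on C1′.

## The problem

Compound 18 is a 1,3-diarylpropan-2-one: two separately substituted benzene rings joined only by the three-carbon chain Ca–Cb–Cc. It has no stereocentre, so the task is purely one of regiochemistry and chemoselectivity: the chain must be built between two crowded arenes with its oxygen on Cb, not on Ca or Cc. Ring A carries ester, chain and phenol on three adjacent carbons, a pattern that electrophilic substitution of a 3-hydroxy-5-methylbenzoate does not give cleanly. Ring B has five substituents, and its one free phenol must stay distinguishable from two methyl ethers. Several groups are fragile. Each phenol lies ortho to a benzylic methylene of the ketone, so acid and heat can close either one onto Cb and dehydrate to a benzofuran. Base can send the Cc enolate into the C1 ester to give a naphthalene-1,3-diol. The C5′ chloride rules out hydrogenolytic deprotection. The feature that opens the synthesis is that the carboxyl carbon on C1 is ortho to C6. One of its oxygens can therefore bond to Cb in the six-membered ring O–Cb=Ca–C6–C1–C(=O), an isocoumarin. In this enol lactone Cb is already at the ketone oxidation level, and one methanolysis releases ketone and methyl ester together.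

## Retrosynthesis

**18 ⇒ 17.** The two phenolic O–H bonds are traced back to methoxymethyl acetals. Benzyl ethers would need hydrogenolysis beside the C5′ chloride. Methyl ethers could not be told from the C4′ and C6′ methoxy groups. Silyl ethers direct metalation poorly and would not survive the basic steps. The methoxymethyl group is also the ortho director that builds both halves, so it does two jobs. The forward step must hydrolyse two aryl acetals without dehydrating the ortho-hydroxybenzyl ketone.

**17 ⇒ 16.** The C1 ester C–OMe bond and the Cb carbonyl are exchanged for a lactone link between the carboxyl oxygen and Cb, giving isocoumarin 16. This removes the free ketone and both acidic methylene problems from every earlier step. It also turns the question "which chain carbon is oxygenated" into "which ring size closes". The neighbouring option, unaided hydration of a 1,3-diarylpropyne, has nothing to choose Cb over Ca. Forward, a catalytic alkoxide transesterification must open the enol lactone and stop before the Cc enolate attacks the new ester.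

**16 ⇒ 5 + 14.** The C6–Ca bond (sp2–sp) and the Cb–O bond are cut together, giving iodo acid 5 and propargyl arene 14. The cut is convergent, the halves are of similar size, and each ring has its full substitution before union. Cutting Ca–Cb or Cb–Cc would instead need enolate or acyl-anion chemistry at benzylic carbons flanked by two ortho substituents, with the C1 ester nearby as a competing electrophile. The forward step must react at C–I and not C–Cl, close 6-endo and not 5-exo, and avoid propargyl–allene isomerisation.

**5 ⇒ 3 ⇒ 1.** The C–I bond of 5 is cut to acid 3. The iodine sits on the one carbon flanked by both the carboxylate and the acetal, the site cooperative directed metalation selects. Acid 3 comes from commercial 3-hydroxy-5-methylbenzoic acid 1 by O-alkylation and saponification of the ester that forms alongside (intermediate 2). The forward metalation must beat addition of the alkyllithium to the carboxylate.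

**14 ⇒ 13 ⇒ 9 + 10.** The terminal C–H of 14 is traced to the C–Si bond of 13. The C1′–Cc bond of 13 is then cut to the metalated form of arene 9 and the silylated propargyl bromide 10. The silyl group is there to block SN2′ attack at the alkyne terminus, which would give an allene. Arene 9 has only two ring hydrogens, equivalent by symmetry and each between two oxygen directors, so metalation has one possible site.

**9 ⇒ 8 ⇒ 6.** The acetal O–C bond of 9 leads to phenol 8. The phenolic C–O bond of 8 is cut to commercial 2-chloro-1,3-dimethoxybenzene 6. The only C–H of 6 without an ortho substituent is the one para to chlorine, so sterically governed C–H borylation and oxidation (through boronate 7) place the oxygen there. Chlorinating a dimethoxyphenol, the neighbouring option, would give ortho/para mixtures.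

## Roads not taken

**Alternative 1:** Ring A is made from a furan. The cut runs through ring A bonds C1–C6 and C2–C3. The precursor is furfuryl ether A1, a 4-methylfuran tethered through O–CH(CH2Ar)–CH2 to a terminal alkyne. In the forward key step a gold catalyst isomerises A1 to the racemic isochroman-5-ol A2. The furan oxygen migrates to become the C5 phenol, and the benzene and pyran rings form together. The merits are real: the phenol is placed by mechanism, not by lithiation selectivity, it arrives unprotected, the isomerisation wastes no atoms, and the fragments are joined by a simple etherification. The weak points are threefold.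
- The tether closes a six-membered oxygen ring, one atom longer than the five-membered cases in which the furan–yne phenol synthesis is most dependable.
- The 2,4-disubstituted furan is not a stock building block.
- A2 is at the wrong oxidation level twice. Its C1 methylene must be oxidised to the carboxyl in the presence of the equally benzylic Cc methylene and a free phenol. After lactone opening, the C3 carbinol must be oxidised to the ketone, and its stereocentre is made only to be erased.

Alternative 1 is better at fixing ring A regiochemistry. Against that, the chosen plan has cooperative 1,3-directed metalation of a purchased ring A, and an intermediate 16 that is already at the correct oxidation level at every carbon, two steps from 18.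

**Alternative 2:** Ring B is made by a Danheiser benzannulation. The cut runs through C1′–C2′ and C5′–C6′. Heating cyclobutenone A3 with ynol ether A4, which already carries ring A and a silyl-protected carbinol at Cb, gives phenol A5. The sequence is vinylketene formation, [2+2] cycloaddition, four-electron ring opening and six-electron closure. Its merit is that chlorine, both methoxy groups and the free C2′ phenol are placed by the mechanism. The phenol emerges already distinct from the methyl ethers, with no protecting group and no aryl–metal species near the chloride. In that respect it is cleaner than the chosen route. The weak points: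
- A4 is a sensitive ynol ether that needs a multistep synthesis of its own.
- The annulation does not address the chain. The Cb oxygen must be installed beforehand by other chemistry and later desilylated and oxidised beside an electron-rich free phenol.
- The cascade needs prolonged heating with an ortho ester positioned to lactonise.

The chosen plan reaches the ring B partner 14 in four steps from 6, with regiochemistry made trivial by the symmetry of phenol 8. It also lets the ring A carboxyl decide where the chain oxygen goes.

**Alternative 3:** Ring A is made by a dimedone-type annulation and aromatised late. The cut runs through C3–C4 and C5–C6. Malonate A7 adds to the propenyl ketone A6 in a Michael reaction, and the ketone α′ carbon then attacks a malonate ester to give cyclohexane-1,3-dione A8. The step uses cheap reagents, needs no transition metal or cryogenic lithiation, and scales well. On cost of the ring-forming step it beats the chosen plan. The weak points lie downstream and upstream.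
- A8 still needs dealkoxycarbonylation and dehydrogenation to a 2-substituted 5-methylresorcinol, whose two oxygens are equivalent. One of them must then be replaced by the carboxyl, by monotriflation and carbonylation, a statistical desymmetrisation that discards an oxygen the annulation just installed.
- The chain ketone must travel as a ketal, and its acidic removal meets the same benzofuran risk, now alongside acetal loss on ring B.
- A6 itself takes several steps.
- The Claisen step must choose α′ over γ deprotonation.

The chosen plan buys both rings aromatic with the carboxyl already on C1, and spends its steps on the one bond set that matters.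

Key step: step 7

Remark: 18 has no stereogenic element, so no step has a stereochemical task; 1, 6 and 10 are taken as purchasable.

## Route

Step 1
Reactants: 1 3-hydroxy-5-methylbenzoic acid
Product: 3 3-(methoxymethoxy)-5-methylbenzoic acid, via methoxymethyl ester 2 (not isolated)
Conditions: MOMCl (2.5 equiv), iPr2NEt, CH2Cl2, 0 °C to rt; then 2 M aq NaOH, MeOH, rt; cold 1 M HCl to pH 4
Reagents that add atoms: chloromethyl methyl ether (MOMCl), COCCl
Why: O-alkylation of phenoxide and carboxylate gives the bis-alkylated ester 2; its acyloxymethyl ester is saponified under mild base while the aryl acetal is inert to hydroxide, so the telescoped protection–saponification should give 3 cleanly.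

Step 2
Reactants: 3 3-(methoxymethoxy)-5-methylbenzoic acid
Product: 5 2-iodo-3-(methoxymethoxy)-5-methylbenzoic acid, via dilithio species 4 (not isolated)
Conditions: s-BuLi (2.2 equiv), TMEDA (2.2 equiv), THF, −78 °C; then I2, −78 °C to rt; aq Na2S2O3; cold 1 M HCl to pH 3–4
Reagents that add atoms: iodine, II
Why: Directed ortho-metalation of an unprotected benzoic acid: the lithium carboxylate and the acetal oxygen both coordinate the base and converge on the one carbon between them, and at −78 °C with TMEDA deprotonation outruns addition to the carboxylate; iodine then traps the aryllithium.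

Step 3
Reactants: 6 2-chloro-1,3-dimethoxybenzene
Product: 8 4-chloro-3,5-dimethoxyphenol, via pinacol arylboronate 7 (not isolated)
Conditions: [Ir(OMe)(cod)]2 (1.5 mol %), 4,4′-di-tert-butyl-2,2′-bipyridine (3 mol %), B2pin2 (1.0 equiv), THF, 80 °C; then KHSO5 (as Oxone, 2KHSO5·KHSO4·K2SO4), acetone–H2O, rt
Reagents that add atoms: potassium peroxymonosulfate KHSO5, [K+].[O-]S(=O)(=O)OO
Why: Iridium-catalysed aromatic C–H borylation is governed by sterics and should select the only hydrogen with no ortho substituent (para to chlorine); ipso-oxidation of the boronate by peroxymonosulfate then gives the phenol in the same flask.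

Step 4
Reactants: 8 4-chloro-3,5-dimethoxyphenol
Product: 9 2-chloro-1,3-dimethoxy-5-(methoxymethoxy)benzene
Conditions: MOMCl (1.3 equiv), iPr2NEt, CH2Cl2, 0 °C to rt
Reagents that add atoms: chloromethyl methyl ether (MOMCl), COCCl
Why: Standard O-alkylation of an unhindered phenol to its methoxymethyl ether, which serves as both protecting group and metalation director.

Step 5
Reactants: 9 2-chloro-1,3-dimethoxy-5-(methoxymethoxy)benzene; 10 3-bromo-1-(trimethylsilyl)prop-1-yne
Product: 13 [3-[3-chloro-2,4-dimethoxy-6-(methoxymethoxy)phenyl]prop-1-yn-1-yl]trimethylsilane, via aryllithium 11 (not isolated), via arylcopper 12 (not isolated)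
Conditions: n-BuLi (1.1 equiv), THF, 0 °C; CuBr·SMe2 (1.1 equiv), −78 to −40 °C; then 10, −78 °C to rt
Reagents that add atoms: none
Why: Directed ortho-metalation between the acetal and a methoxy group (the two open positions are equivalent, and the chloride has no ortho hydrogen, so no aryne can form), lithium-to-copper transmetalation, then SN2 substitution of the propargylic bromide; the silyl group shields the alkyne terminus against SN2′ attack, so the propargyl arene and not an allene is expected.

Step 6
Reactants: 13 [3-[3-chloro-2,4-dimethoxy-6-(methoxymethoxy)phenyl]prop-1-yn-1-yl]trimethylsilane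
Product: 14 2-chloro-1,3-dimethoxy-5-(methoxymethoxy)-4-(prop-2-yn-1-yl)benzene
Conditions: K2CO3 (0.2 equiv), MeOH, 0 °C to rt
Reagents that add atoms: none
Why: Base-catalysed protodesilylation of an alkynylsilane by methanolic carbonate; the base is too weak and the time too short to move the triple bond into conjugation with ring B.

Step 7
Reactants: 5 2-iodo-3-(methoxymethoxy)-5-methylbenzoic acid; 14 2-chloro-1,3-dimethoxy-5-(methoxymethoxy)-4-(prop-2-yn-1-yl)benzene
Product: 16 3-[[3-chloro-2,4-dimethoxy-6-(methoxymethoxy)phenyl]methyl]-5-(methoxymethoxy)-7-methyl-1H-isochromen-1-one, via 2-alkynylbenzoic acid 15 (not isolated)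
Conditions: Pd(PPh3)4 (5 mol %), ZnCl2 (1.0 equiv), Et3N (5 equiv), degassed DMF, 90–100 °C
Reagents that add atoms: none
Why: Zerovalent palladium inserts into the C–I bond of the carboxylate of 5, the zinc acetylide formed from 14 with ZnCl2 and Et3N transmetalates, and reductive elimination makes the C6–Ca bond to give 15 as its carboxylate. The alkyne of 15, activated by zinc or divalent palladium, is then attacked anti by the neighbouring carboxylate oxygen at the distal carbon Cb, and protonolysis of the vinyl–metal bond releases 16. The closest known reaction type is the palladium/zinc-mediated coupling–cyclisation of 2-iodobenzoic acids with terminal alkynes to 3-substituted isocoumarins. The one ring formed, the pyranone, closes in the 6-endo-dig mode; no stereocentre is created. The selectivity needed is 6-endo over 5-exo-dig closure to an alkylidenephthalide, and it is favoured by the zinc co-metal in place of copper and by the sp3 (benzylic) substituent on the alkyne. Chemoselectivity for C–I over the C5′–Cl bond follows from the large difference in oxidative-addition rates with a triphenylphosphine catalyst. Et3N is too weak to isomerise the propargylic methylene to an allene, and the amine-buffered medium should leave both acetals intact.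

Step 8
Reactants: 16 3-[[3-chloro-2,4-dimethoxy-6-(methoxymethoxy)phenyl]methyl]-5-(methoxymethoxy)-7-methyl-1H-isochromen-1-one
Product: 17 methyl 2-[3-[3-chloro-2,4-dimethoxy-6-(methoxymethoxy)phenyl]-2-oxopropyl]-3-(methoxymethoxy)-5-methylbenzoate
Conditions: NaOMe (0.3 equiv), MeOH–THF, 0 °C to rt; AcOH quench
Reagents that add atoms: methanol, CO
Why: Alkoxide transesterification of an enol lactone: methoxide adds to the lactone carbonyl, the enolate of the Cb ketone leaves and is protonated at Ca by the solvent, regenerating methoxide; low temperature and catalytic base keep the Cc enolate from attacking the new ester (Dieckmann-type closure).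

Step 9
Reactants: 17 methyl 2-[3-[3-chloro-2,4-dimethoxy-6-(methoxymethoxy)phenyl]-2-oxopropyl]-3-(methoxymethoxy)-5-methylbenzoate
Product: 18 methyl 2-[3-(3-chloro-6-hydroxy-2,4-dimethoxyphenyl)-2-oxopropyl]-3-hydroxy-5-methylbenzoate
Conditions: 3 M aq HCl, MeOH–THF, rt, stopped at full conversion; NaHCO3 work-up
Reagents that add atoms: none
Why: Acid-catalysed hydrolysis of the two aryl methoxymethyl acetals; aryl methyl ethers, the methyl ester and the aryl chloride are inert, and aqueous acid at room temperature should keep any cyclic hemiketal in equilibrium with the open ketone without dehydrating it to a benzofuran.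

## Compound list

1 | 3-hydroxy-5-methylbenzoic acid | Cc1cc(O)cc(C(=O)O)c1 | starting material
2 | methoxymethyl 3-(methoxymethoxy)-5-methylbenzoate | COCOC(=O)c1cc(C)cc(OCOC)c1 | intermediate (not isolated)
3 | 3-(methoxymethoxy)-5-methylbenzoic acid | COCOc1cc(C)cc(C(=O)O)c1 | intermediate
4 | lithium 2-lithio-3-(methoxymethoxy)-5-methylbenzoate | [Li]c1c(OCOC)cc(C)cc1C(=O)[O-].[Li+] | intermediate (not isolated)
5 | 2-iodo-3-(methoxymethoxy)-5-methylbenzoic acid | COCOc1cc(C)cc(C(=O)O)c1I | intermediate
6 | 2-chloro-1,3-dimethoxybenzene | COc1cccc(OC)c1Cl | starting material
7 | 2-(4-chloro-3,5-dimethoxyphenyl)-4,4,5,5-tetramethyl-1,3,2-dioxaborolane | COc1cc(B2OC(C)(C)C(C)(C)O2)cc(OC)c1Cl | intermediate (not isolated)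
8 | 4-chloro-3,5-dimethoxyphenol | COc1cc(O)cc(OC)c1Cl | intermediate
9 | 2-chloro-1,3-dimethoxy-5-(methoxymethoxy)benzene | COCOc1cc(OC)c(Cl)c(OC)c1 | intermediate
10 | 3-bromo-1-(trimethylsilyl)prop-1-yne | C[Si](C)(C)C#CCBr | starting material
11 | [3-chloro-2,4-dimethoxy-6-(methoxymethoxy)phenyl]lithium | [Li]c1c(OCOC)cc(OC)c(Cl)c1OC | intermediate (not isolated)
12 | [3-chloro-2,4-dimethoxy-6-(methoxymethoxy)phenyl]copper | [Cu]c1c(OCOC)cc(OC)c(Cl)c1OC | intermediate (not isolated)
13 | [3-[3-chloro-2,4-dimethoxy-6-(methoxymethoxy)phenyl]prop-1-yn-1-yl]trimethylsilane | C[Si](C)(C)C#CCc1c(OCOC)cc(OC)c(Cl)c1OC | intermediate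
14 | 2-chloro-1,3-dimethoxy-5-(methoxymethoxy)-4-(prop-2-yn-1-yl)benzene | C#CCc1c(OCOC)cc(OC)c(Cl)c1OC | intermediate
15 | 2-[3-[3-chloro-2,4-dimethoxy-6-(methoxymethoxy)phenyl]prop-1-yn-1-yl]-3-(methoxymethoxy)-5-methylbenzoic acid | Cc1cc(OCOC)c(C#CCc2c(OCOC)cc(OC)c(Cl)c2OC)c(C(=O)O)c1 | intermediate (not isolated)
16 | 3-[[3-chloro-2,4-dimethoxy-6-(methoxymethoxy)phenyl]methyl]-5-(methoxymethoxy)-7-methyl-1H-isochromen-1-one | Cc1cc(OCOC)c2C=C(Cc3c(OCOC)cc(OC)c(Cl)c3OC)OC(=O)c2c1 | intermediate
17 | methyl 2-[3-[3-chloro-2,4-dimethoxy-6-(methoxymethoxy)phenyl]-2-oxopropyl]-3-(methoxymethoxy)-5-methylbenzoate | COC(=O)c1cc(C)cc(OCOC)c1CC(=O)Cc1c(OCOC)cc(OC)c(Cl)c1OC | intermediate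
18 | methyl 2-[3-(3-chloro-6-hydroxy-2,4-dimethoxyphenyl)-2-oxopropyl]-3-hydroxy-5-methylbenzoate | COC(=O)c1cc(C)cc(O)c1CC(=O)Cc1c(O)cc(OC)c(Cl)c1OC | target

## Step count and least certain steps

Total steps: 9. Longest linear sequence: 7 steps (steps 3, 4, 5, 6, 7, 8, 9, from 6 to 18); the ring A branch (steps 1 and 2) joins at step 7.

**Step 7 (key step).**
- What may go wrong: closure of the carboxylate onto Ca in the 5-exo mode. This is helped electronically because the ring A acetal oxygen ortho to the alkyne pushes electron density toward Cb.
- Base-mediated isomerisation of the propargylic methylene to an allene, before or after coupling.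
- Slow oxidative addition at the doubly ortho-substituted iodide, with protodeiodination taking over.
- Fallback: it sets out from 5 and returns at 17, bypassing 16.
  - Acid 5 is methylated (MeI, K2CO3, DMF) to methyl 2-iodo-3-(methoxymethoxy)-5-methylbenzoate F1.
  - A room-temperature Sonogashira coupling of F1 with 14 (PdCl2(PPh3)2, CuI, iPr2NH, THF) gives methyl 2-[3-[3-chloro-2,4-dimethoxy-6-(methoxymethoxy)phenyl]prop-1-yn-1-yl]-3-(methoxymethoxy)-5-methylbenzoate F2. With no free carboxylate present, no lactone can form at this stage.
  - A cationic monovalent gold catalyst (Ph3PAuCl/AgOTf, wet 1,4-dioxane, rt) then hydrates the alkyne of F2 with ester participation. The ester carbonyl oxygen adds 6-endo to Cb, the mode by which ortho-alkynylbenzoate esters are known to release isocoumarins under gold catalysis. Water opens the resulting 1-methoxyisochromenylium ion at C1 to give 17. Should methanol be lost instead, the product is 16, which is also on the route.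

**Step 9.**
- What may go wrong: acid-promoted cyclodehydration of either freed ortho-hydroxybenzyl ketone to a 2-substituted benzofuran while the acetals are still hydrolysing. The electron-rich ring B phenol is the more likely to do so.
- Fallback: it sets out from 16 and returns at 18, with the order of the last two operations reversed.
  - The acetals are removed from 16 with HCl in MeOH, where there is no ketone to trap a phenol. This gives 3-[(3-chloro-6-hydroxy-2,4-dimethoxyphenyl)methyl]-5-hydroxy-7-methyl-1H-isochromen-1-one F3.
  - F3 is opened with excess NaOMe in MeOH under argon and neutralised into a pH 6 buffer, so the ketone of 18 is only ever exposed to base and near-neutral water.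

**Step 8.**
- What may go wrong: intramolecular Claisen (Dieckmann-type) attack of the Cc enolate on the newly formed C1 ester, leading on to a naphthalene-1,3-diol.
- Incomplete opening, or relactonisation during an acidic work-up.
- Fallback: it sets out from 16 and returns at 17.
  - Saponification (LiOH, THF–H2O, 0 °C) gives 2-[3-[3-chloro-2,4-dimethoxy-6-(methoxymethoxy)phenyl]-2-oxopropyl]-3-(methoxymethoxy)-5-methylbenzoic acid F4. Its carboxylate cannot act as an acylating agent, so the Claisen pathway is closed.
  - After acidification to pH 5, F4 is esterified under neutral conditions with TMSCHN2 in toluene–MeOH to give 17.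

**Step 5.**
- What may go wrong: SN2′ delivery of the aryl group giving a silylallene.
- Sluggish substitution by the doubly ortho-substituted arylcopper.
- Oxidative homocoupling of the arylcopper.
- Fallback: it sets out from 9 and returns at 14, bypassing 13.
  - Lithiated 9 (n-BuLi, THF, 0 °C) is quenched with ethylene oxide to give 2-[3-chloro-2,4-dimethoxy-6-(methoxymethoxy)phenyl]ethan-1-ol F5.
  - Dess–Martin oxidation buffered with NaHCO3 gives 2-[3-chloro-2,4-dimethoxy-6-(methoxymethoxy)phenyl]acetaldehyde F6.
  - Ohira–Bestmann homologation (dimethyl (1-diazo-2-oxopropyl)phosphonate, K2CO3, MeOH, 0 °C to rt) converts F6 to 14. The propargyl unit is thus built carbon by carbon, with no propargylic electrophile involved.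

**Step 2.**
- What may go wrong: addition of s-BuLi to the lithium carboxylate giving a ketone.
- Metalation at one of the singly activated ring positions.
- Incomplete trapping by iodine.
- Fallback: it sets out from 2 and returns at 5.
  - Ester 2 is isolated after the alkylation stage of step 1 instead of being saponified.
  - It is magnesiated between ester and acetal with the ester-tolerant amide base TMPMgCl·LiCl (THF, 0 °C to rt) and quenched with I2 to give methoxymethyl 2-iodo-3-(methoxymethoxy)-5-methylbenzoate F7.
  - Mild saponification of F7 (aq NaOH, MeOH) gives 5.

## Further compounds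

F1 | step 7 | methyl 2-iodo-3-(methoxymethoxy)-5-methylbenzoate | COC(=O)c1cc(C)cc(OCOC)c1I
F2 | step 7 | methyl 2-[3-[3-chloro-2,4-dimethoxy-6-(methoxymethoxy)phenyl]prop-1-yn-1-yl]-3-(methoxymethoxy)-5-methylbenzoate | COC(=O)c1cc(C)cc(OCOC)c1C#CCc1c(OCOC)cc(OC)c(Cl)c1OC
F3 | step 9 | 3-[(3-chloro-6-hydroxy-2,4-dimethoxyphenyl)methyl]-5-hydroxy-7-methyl-1H-isochromen-1-one | Cc1cc(O)c2C=C(Cc3c(O)cc(OC)c(Cl)c3OC)OC(=O)c2c1
F4 | step 8 | 2-[3-[3-chloro-2,4-dimethoxy-6-(methoxymethoxy)phenyl]-2-oxopropyl]-3-(methoxymethoxy)-5-methylbenzoic acid | OC(=O)c1cc(C)cc(OCOC)c1CC(=O)Cc1c(OCOC)cc(OC)c(Cl)c1OC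
F5 | step 5 | 2-[3-chloro-2,4-dimethoxy-6-(methoxymethoxy)phenyl]ethan-1-ol | OCCc1c(OCOC)cc(OC)c(Cl)c1OC
F6 | step 5 | 2-[3-chloro-2,4-dimethoxy-6-(methoxymethoxy)phenyl]acetaldehyde | O=CCc1c(OCOC)cc(OC)c(Cl)c1OC
F7 | step 2 | methoxymethyl 2-iodo-3-(methoxymethoxy)-5-methylbenzoate | COCOC(=O)c1cc(C)cc(OCOC)c1I
A1 | alternative 1 | racemic 2-[[[1-[3-chloro-2,4-dimethoxy-6-(methoxymethoxy)phenyl]pent-4-yn-2-yl]oxy]methyl]-4-methylfuran | C#CCC(Cc1c(OCOC)cc(OC)c(Cl)c1OC)OCc1cc(C)co1
A2 | alternative 1 | racemic 3-[[3-chloro-2,4-dimethoxy-6-(methoxymethoxy)phenyl]methyl]-7-methyl-3,4-dihydro-1H-isochromen-5-ol | Cc1cc(O)c2c(c1)COC(Cc1c(OCOC)cc(OC)c(Cl)c1OC)C2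
A3 | alternative 2 | 2-chloro-3-methoxycyclobut-2-en-1-one | COC1=C(Cl)C(=O)C1
A4 | alternative 2 | racemic methyl 2-[2-[tert-butyl(dimethyl)silyl]oxy-5-methoxypent-4-yn-1-yl]-3-(methoxymethoxy)-5-methylbenzoate | COC#CCC(O[Si](C)(C)C(C)(C)C)Cc1c(OCOC)cc(C)cc1C(=O)OC
A5 | alternative 2 | racemic methyl 2-[2-[tert-butyl(dimethyl)silyl]oxy-3-(3-chloro-6-hydroxy-2,4-dimethoxyphenyl)propyl]-3-(methoxymethoxy)-5-methylbenzoate | COC(=O)c1cc(C)cc(OCOC)c1CC(O[Si](C)(C)C(C)(C)C)Cc1c(O)cc(OC)c(Cl)c1OC
A6 | alternative 3 | (E)-1-[2-[[3-chloro-2,4-dimethoxy-6-(methoxymethoxy)phenyl]methyl]-1,3-dioxolan-2-yl]hex-4-en-3-one | C/C=C/C(=O)CCC1(Cc2c(OCOC)cc(OC)c(Cl)c2OC)OCCO1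
A7 | alternative 3 | dimethyl malonate | COC(=O)CC(=O)OC
A8 | alternative 3 | methyl 3-[[2-[[3-chloro-2,4-dimethoxy-6-(methoxymethoxy)phenyl]methyl]-1,3-dioxolan-2-yl]methyl]-6-methyl-2,4-dioxocyclohexane-1-carboxylate (mixture of diastereomers and tautomers) | COC(=O)C1C(C)CC(=O)C(CC2(Cc3c(OCOC)cc(OC)c(Cl)c3OC)OCCO2)C1=O
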